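**Conventions.** The units are lettered from the orsellinate end: ring A (orsellinate), unit B (3-hydroxybutanoate), ring C (central resorcylate), unit D (3-hydroxybutanoate), ring E (terminal resorcinol). Ring C is numbered C1 (carboxyl-bearing carbon), C2 and C4 (oxygenated carbons), C6 (carbon bearing the 2-acyloxypropyl chain).

## Analysis of the target

Hansforester A is an open-chain pentamer with no ring other than three benzene rings: ring A is esterified to unit B, B to the side-chain carbinol of ring C, the ring C carboxyl to unit D, and D to the side-chain carbinol of ring E. All four stereocentres are methyl-bearing secondary carbinol carbons of R configuration. They are at least five atoms apart, so none can direct another and each must come from the chiral pool or from reagent control. Two of the four ester bonds (B to C, D to E) are ordinary aliphatic esters. The other two (A to B, C to D) are benzoates whose carbonyl is flanked on both ortho positions, so attack at that carbonyl is slow. The beta-acyloxy esters of units B and D lose carboxylate by E1cB under base. A free ring C carbinol can close onto its own ortho carboxyl to a dihydroisocoumarin. The six phenols must stay masked until the end. The structural feature on which the plan rests is the contiguous array on ring C: the carboxyl at C1 and the side-chain CH2 at C6 sit on neighbouring carbons directly beside the C2 oxygen, with the second oxygen at C4. This is the pattern produced when a 3,5-dioxygenated benzyne, with its triple bond between C1 and C6, inserts into the C–C bond of a malonate.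

## Retrosynthetic reasoning

**Phenol release.** Target 31 is traced to its hexabenzyl ether 30 by cutting six benzyl–oxygen bonds. Hydrogenolysis is neutral and spares the base-labile beta-acyloxy esters. All ester oxygens sit on homobenzylic carbons, so nothing else is cleaved.

**Ester D to E.** In 30 the acyl–oxygen bond between unit D and the ring E carbinol is cut, giving acid 25 and alcohol 29. This is the least hindered ester and is therefore left for the last coupling, where a carbodiimide esterification only has to join an unhindered acid to an unhindered secondary alcohol.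

**Ring E carbinol.** Alcohol 29 is cut at the aryl–CH2 bond into aryl bromide 26 and epoxide 27. Ring E has no carboxyl, so an aryl Grignard opening of the chiral-pool epoxide at its CH2 carbon gives the carbinol in one step with the stereocentre untouched.

**Ester C to D.** Acid 25 comes from its tert-butyl ester 24, which is cut at the alkyl–oxygen bond of the hindered benzoate into acid 23 and tert-butyl (S)-3-hydroxybutanoate 19. Cutting on the alkyl side means the flanked ring C carboxyl only acts as a nucleophile. The forward reaction is a Mitsunobu esterification, whose inversion turns the S alcohol into the R ester. The partner 19 is cheap and can be used in excess.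

**Ester B to C and the allyl block.** Acid 23 is the deallylation product of allyl ester 22, which is cut at the acyl–oxygen bond of the B-to-C ester into acid 21 and carbinol 15. An allyl ester on ring C is required here. Once units A and B are attached, a simple alkyl benzoate at C1 could not be hydrolysed without destroying the other esters. The allyl group leaves under palladium catalysis without any reagent approaching the carbonyl.

**Fragment A–B.** Acid 21 arises from tert-butyl ester 20. This is cut, as above, at the alkyl–oxygen bond into acid 18 and a second equivalent of 19 (Mitsunobu with inversion). Acid 18 comes from commercial methyl orsellinate 16 through the dibenzyl ether 17.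

**Ring C carbinol.** Carbinol 15 is traced to ketone 14 by a C–H disconnection (enantioselective reduction). Ketone 14 is traced through Weinreb amide 13 and mono-acid 12 to the diallyl homophthalate 11. The sequence uses the fact that the aliphatic ester of 11 is far more accessible than the flanked benzoate.

**Key disconnection.** In 11 the C6–CH2 bond and the C1–C(=O) bond are cut together, giving aryne 10 and diallyl malonate 9. Both carbon neighbours of ring C are installed in one step, with the oxygens already at C2 and C4. The allyl esters of 9 supply the orthogonal ring C ester at no extra cost.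

**Aryne precursor.** Aryne 10 is generated from silyl triflate 8. This is reached from phenol 1 in three operations: carbamate 2, carbamate-directed ortho-silylation to 6 (via 3, 4 and 5), then carbamate cleavage and triflation via phenol 7. The ring is symmetric, so only one ortho-silylated product is possible.

## Alternatives that were turned down

**Alternative 1:** Here an aromatic ring is built rather than functionalised. Ring E (and by extension ring C) would be cut into the (R)-enone A2, whose beta-carbon is the former carboxyl carbon of a chiral-pool 3-hydroxybutanoate, and dimethyl malonate A3. In the forward step NaOMe would promote Michael addition of A3 to A2 and Claisen closure of the methyl ketone enolate onto a malonate ester, giving the cyclohexane-1,3-dione A1.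
- For: the carbinol stereocentre is bought, not made, and the reagents are cheap. A1 already has its ester carbon between an oxygenated carbon and the side-chain carbon, so the same intermediate could in principle serve ring C. On stereocontrol this is stronger than the chosen route, which needs an enantioselective reduction for ring C.
- Against: A1 is at the wrong oxidation level and must be dehydrogenated to the resorcinol in the presence of a silyl ether. For ring E the ester carbon must then be removed by hydrolysis and decarboxylation. That is five or more steps for a fragment that 26 and 27 give in one.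
- Comparison: used for ring C, this would end in a methyl resorcylate whose flanked ester has to be cleaved under forcing conditions. The chosen route starts from an arene at the correct oxidation level and delivers ring C with an orthogonally removable ester.

**Alternative 2:** Ring C would be formed last, by cutting the C-to-D ester C–O bond and the C1–C6 ring bond. In the forward step the diketo-dioxinone A5 (already carrying units A and B) would lose its acetonide by thermal cycloreversion. The acylketene would be captured by the secondary hydroxyl of the D–E alcohol A6 (also the key-step product of Alternative 3). The resulting 3,5,7-triketo ester would be closed by Cs2CO3 and then acid, through aldol condensation and dehydration, to the resorcylate A4.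
- For: the hindered benzoate is made at the ketene stage, before the ortho substituents exist. This is a better answer to the C-to-D bond than the Mitsunobu reaction of the chosen route. A4 is one hydrogenolysis from the target.
- Against: in A5 the B-unit oxygen is beta to the ketone that becomes C6, and the basic cyclisation invites E1cB loss of the whole A–B carboxylate. A5 itself requires several enolate acylations on enolisable polycarbonyl intermediates that are hard to purify. A failure would come at the last C–C bond-forming step with nearly all material committed.
- Comparison: the chosen route is less convergent at this bond. In return it uses stable aromatic intermediates and places its one uncertain C–C bond formation early, on a simple precursor.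

**Alternative 3:** Unit D would be assembled rather than bought, by cutting its C1–C2 bond and its ester C–O bond. In the forward step Co2(CO)8 with 3-hydroxypyridine under CO would open epoxide 27 at its CH2 carbon with the Co(CO)4 anion. CO would insert, and the acylcobalt would be cleaved by alcohol 29 to give the beta-hydroxy ester A6.
- For: the hydroxy acid and its ester bond form in one step from a cheap epoxide, with no protecting group on the D hydroxyl. For the D–E fragment alone this is more step-economic than any protected hydroxy-acid coupling.
- Against: alkoxycarbonylation is dependable when the alcohol is the solvent. With a stoichiometric, bulky secondary alcohol the acylcobalt is cleaved slowly, and beta-lactone formation, oligoesters from the product's own hydroxyl and isomerisation of the epoxide to a ketone are expected to compete. It also needs CO pressure.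
- Comparison: it solves the one unit that is commercial in both enantiomeric forms and leaves ring C unaddressed. The chosen route buys unit D and spends its demanding step on ring C, the only unit that cannot be bought.

Key step: step 4

Assumption: compounds 1, 9, 16, 19, 26 and 27 are taken as purchasable; 1 and 26 are otherwise one benzylation step from phloroglucinol and 5-bromoresorcinol.

## Route

**Step 1**
Reactants: 1 3,5-bis(benzyloxy)phenol
Product: 2 3,5-bis(benzyloxy)phenyl N-isopropylcarbamate
Conditions: i-PrNCO, Et3N (cat.), CH2Cl2, rt
Reagents that add atoms: isopropyl isocyanate, CC(C)N=C=O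
Why: Amine-catalysed addition of the phenol to the isocyanate gives the N-monoalkyl carbamate, which is the strongest ortho-directing group on the ring and can later be removed by E1cB elimination under mild base.

**Step 2**
Reactants: 2 3,5-bis(benzyloxy)phenyl N-isopropylcarbamate
Product: 6 3,5-bis(benzyloxy)-2-(trimethylsilyl)phenyl N-isopropylcarbamate, via N-silyl carbamate 3 (not isolated), via aryllithium 4 (not isolated), via C-silyl N-silyl carbamate 5 (not isolated)
Conditions: TMEDA, TBSOTf, Et2O, 0 °C to rt; TMEDA, n-BuLi, −78 °C; TMSCl, −78 °C to rt; aq NaHSO4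
Reagents that add atoms: chlorotrimethylsilane, C[Si](C)(C)Cl
Why: Directed ortho-metalation (Snieckus type) of the carbamate after in situ N-silylation, which blocks N–H deprotonation and isocyanate loss; C2 lies between the carbamate oxygen and a benzyloxy group and is the cooperatively activated site (C2 and C6 are equivalent by symmetry), and the N–Si bond is hydrolysed on acidic work-up.

**Step 3**
Reactants: 6 3,5-bis(benzyloxy)-2-(trimethylsilyl)phenyl N-isopropylcarbamate
Product: 8 3,5-bis(benzyloxy)-2-(trimethylsilyl)phenyl trifluoromethanesulfonate, via silylphenol 7 (not isolated)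
Conditions: DBU, Et2NH, MeCN, 40 °C; then PhNTf2, rt
Reagents that add atoms: N-phenylbis(trifluoromethanesulfonimide), O=S(=O)(N(c1ccccc1)S(=O)(=O)C(F)(F)F)C(F)(F)F
Why: DBU removes the carbamate N–H and the anion expels the phenoxide (E1cB); the isopropyl isocyanate set free is trapped by diethylamine as a urea, and the phenoxide is triflated in the same flask by the mild triflyl donor without protodesilylation.

**Step 4**
Reactants: 8 3,5-bis(benzyloxy)-2-(trimethylsilyl)phenyl trifluoromethanesulfonate; 9 diallyl malonate
Product: 11 allyl 2,4-bis(benzyloxy)-6-[2-(allyloxy)-2-oxoethyl]benzoate (diallyl 3,5-bis(benzyloxy)homophthalate), via 3,5-bis(benzyloxy)benzyne 10 (not isolated)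
Conditions: CsF (3 equiv), 9 (2 equiv), MeCN, 70 °C, slow addition of 8
Reagents that add atoms: none
Why: Fluoride attacks the silicon of 8 and the resulting aryl anion expels the ortho triflate, so aryne 10 forms with its triple bond between the carbons that become C1 and C6 of ring C. The caesium enolate of 9, formed by fluoride acting as base, adds through carbon to C6, the terminus remote from the C2 benzyloxy group, because this places the developing aryl anion at C1 beside the inductively withdrawing oxygen; the C4 benzyloxy group exerts only a weak opposite bias. The C1 anion then attacks the adjacent ester carbonyl (4-exo-trig) to give a benzocyclobutenoxide, which opens by retro-aldol-type cleavage of the former malonate C–C bond to the arylacetate enolate, and protonation gives 11. The C6–CH2 and C1–C(=O) bonds are thus made in one operation; the four-membered ring is only transient, no ring remains in 11 and no stereocentre is formed. The closest known reaction type is the fluoride-induced insertion of arynes into the C–C sigma bond of malonates and beta-keto esters (acyl-alkylation). The step needs C- over O-arylation, acyl transfer ahead of protonation of the aryl anion, and a single arylation; the soft carbon nucleophile, the aprotic medium with the ester held next to the anion, and the use of 9 in excess (it is far more acidic than 11) with slow addition of 8 should secure these. The allyl esters are spectators, since an isolated terminal alkene cannot compete with the enolate for the aryne.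

**Step 5**
Reactants: 11 allyl 2,4-bis(benzyloxy)-6-[2-(allyloxy)-2-oxoethyl]benzoate
Product: 12 {2-[(allyloxy)carbonyl]-3,5-bis(benzyloxy)phenyl}acetic acid
Conditions: LiOH·H2O (1.1 equiv), THF/H2O (3:1), 0 °C; then 1 M HCl
Reagents that add atoms: lithium hydroxide, [Li+].[OH-]
Why: Saponification discriminates on steric grounds: the aliphatic ester is unhindered, whereas the benzoate carbonyl is flanked by the C2 benzyloxy group and the C6 side chain and resists hydroxide at 0 °C.

**Step 6**
Reactants: 12 {2-[(allyloxy)carbonyl]-3,5-bis(benzyloxy)phenyl}acetic acid
Product: 13 allyl 2,4-bis(benzyloxy)-6-{2-[methoxy(methyl)amino]-2-oxoethyl}benzoate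
Conditions: MeNHOMe·HCl, EDC·HCl, HOBt (cat.), i-Pr2NEt, CH2Cl2, 0 °C to rt
Reagents that add atoms: N,O-dimethylhydroxylamine hydrochloride, CNOC.Cl
Why: Carbodiimide-mediated amidation to the Weinreb amide, chosen so that the organometallic addition that follows stops at the ketone.

**Step 7**
Reactants: 13 allyl 2,4-bis(benzyloxy)-6-{2-[methoxy(methyl)amino]-2-oxoethyl}benzoate
Product: 14 allyl 2,4-bis(benzyloxy)-6-(2-oxopropyl)benzoate
Conditions: MeMgBr, THF, −20 to 0 °C; aq NH4Cl
Reagents that add atoms: methylmagnesium bromide, C[Mg]Br
Why: Weinreb ketone synthesis; the magnesium-chelated tetrahedral adduct persists until the quench, so neither over-addition nor enolate closure of the product onto the ortho ester can occur, and the doubly ortho-substituted allyl benzoate is too hindered to react at this temperature.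

**Step 8**
Reactants: 14 allyl 2,4-bis(benzyloxy)-6-(2-oxopropyl)benzoate
Product: 15 allyl 2,4-bis(benzyloxy)-6-[(2R)-2-hydroxypropyl]benzoate
Conditions: (S)-Me-CBS oxazaborolidine (20 mol%), catecholborane, toluene, −78 to −40 °C; MeOH
Reagents that add atoms: none
Why: Corey–Bakshi–Shibata reduction; the ketone binds the ring boron of the (S)-oxazaborolidine anti to the larger arylmethyl group (made bulkier by its ortho ester) and hydride from the nitrogen-bound catecholborane is delivered to the Si face, which gives the (R)-carbinol. Catecholborane does not hydroborate the allyl C=C bond at this temperature, and the neutral medium avoids alkoxide-induced lactonisation onto the ortho ester.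

**Step 9**
Reactants: 16 methyl 2,4-dihydroxy-6-methylbenzoate (methyl orsellinate)
Product: 17 methyl 2,4-bis(benzyloxy)-6-methylbenzoate
Conditions: BnBr, K2CO3, DMF, 60 °C
Reagents that add atoms: benzyl bromide, BrCc1ccccc1
Why: Williamson etherification of both phenols; heating in DMF is needed for the C2 hydroxyl, which is hydrogen-bonded to the ester carbonyl.

**Step 10**
Reactants: 17 methyl 2,4-bis(benzyloxy)-6-methylbenzoate
Product: 18 2,4-bis(benzyloxy)-6-methylbenzoic acid
Conditions: KOH, DMSO/H2O, 90 °C; then HCl
Reagents that add atoms: potassium hydroxide, [K+].[OH-]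
Why: Forcing saponification of a di-ortho-substituted methyl benzoate, using poorly solvated hydroxide in wet DMSO; with both phenols benzylated the acid is not prone to decarboxylation.

**Step 11**
Reactants: 18 2,4-bis(benzyloxy)-6-methylbenzoic acid; 19 tert-butyl (3S)-3-hydroxybutanoate
Product: 20 tert-butyl (3R)-3-{[2,4-bis(benzyloxy)-6-methylbenzoyl]oxy}butanoate
Conditions: PPh3, DIAD, toluene, 0 °C to rt
Reagents that add atoms: none
Why: Mitsunobu esterification; the hindered acid acts only as the nucleophile, so the shielding of its carbonyl does not matter, and SN2 displacement of the oxyphosphonium group inverts the (S)-carbinol of 19 to the (R)-ester.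

**Step 12**
Reactants: 20 tert-butyl (3R)-3-{[2,4-bis(benzyloxy)-6-methylbenzoyl]oxy}butanoate
Product: 21 (3R)-3-{[2,4-bis(benzyloxy)-6-methylbenzoyl]oxy}butanoic acid
Conditions: TFA/CH2Cl2 (1:4), 0 °C to rt
Reagents that add atoms: none
Why: Acidolysis of the tert-butyl ester by alkyl–oxygen cleavage through the tert-butyl cation; the secondary benzoate, the benzyl ethers and the stereocentre are not affected by brief exposure.

**Step 13**
Reactants: 21 (3R)-3-{[2,4-bis(benzyloxy)-6-methylbenzoyl]oxy}butanoic acid; 15 allyl 2,4-bis(benzyloxy)-6-[(2R)-2-hydroxypropyl]benzoate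
Product: 22 allyl 2,4-bis(benzyloxy)-6-{(2R)-2-[((3R)-3-{[2,4-bis(benzyloxy)-6-methylbenzoyl]oxy}butanoyl)oxy]propyl}benzoate (A–B–C allyl ester)
Conditions: EDC·HCl, DMAP (cat.), CH2Cl2, 0 °C to rt
Reagents that add atoms: none
Why: Steglich esterification; the acylpyridinium from 21 should acylate the unhindered secondary carbinol of 15 faster than 15 can lactonise onto its own hindered allyl ester, and the carbinol configuration is retained because no bond to the stereocentre is broken.

**Step 14**
Reactants: 22 A–B–C allyl ester
Product: 23 2,4-bis(benzyloxy)-6-{(2R)-2-[((3R)-3-{[2,4-bis(benzyloxy)-6-methylbenzoyl]oxy}butanoyl)oxy]propyl}benzoic acid (A–B–C acid)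
Conditions: Pd(PPh3)4 (5 mol%), morpholine, THF, rt
Reagents that add atoms: none
Why: Tsuji–Trost-type deallylation; zerovalent palladium ionises the allyl–oxygen bond to a pi-allyl complex that morpholine intercepts, so the flanked carboxyl is released without any nucleophile reaching its carbonyl and the three other esters remain.

**Step 15**
Reactants: 23 A–B–C acid; 19 tert-butyl (3S)-3-hydroxybutanoate
Product: 24 tert-butyl (3R)-3-[(2,4-bis(benzyloxy)-6-{(2R)-2-[((3R)-3-{[2,4-bis(benzyloxy)-6-methylbenzoyl]oxy}butanoyl)oxy]propyl}benzoyl)oxy]butanoate (A–B–C–D tert-butyl ester)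
Conditions: PPh3, DIAD, 19 (2 equiv), toluene, 0 °C to rt
Reagents that add atoms: none
Why: Second Mitsunobu esterification with inversion, (S)-19 giving the (R)-configured unit D; the flanked ring C carboxylate again only has to act as nucleophile at the unhindered activated carbinol carbon.

**Step 16**
Reactants: 24 A–B–C–D tert-butyl ester
Product: 25 (3R)-3-[(2,4-bis(benzyloxy)-6-{(2R)-2-[((3R)-3-{[2,4-bis(benzyloxy)-6-methylbenzoyl]oxy}butanoyl)oxy]propyl}benzoyl)oxy]butanoic acid (A–B–C–D acid)
Conditions: TFA/CH2Cl2 (1:4), 0 °C
Reagents that add atoms: none
Why: tert-Butyl ester acidolysis as in step 12; the other ester groups are secondary alkyl esters that do not ionise under these conditions.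

**Step 17**
Reactants: 26 1-bromo-3,5-bis(benzyloxy)benzene; 27 (R)-2-methyloxirane ((R)-propylene oxide)
Product: 29 (2R)-1-[3,5-bis(benzyloxy)phenyl]propan-2-ol, via arylmagnesium bromide 28 (not isolated)
Conditions: Mg, THF, reflux; then CuI (10 mol%), 27, −30 to 0 °C; aq NH4Cl
Reagents that add atoms: none
Why: Copper-catalysed opening of the epoxide by the aryl Grignard reagent at the unsubstituted carbon; the stereocentre of 27 is not touched, so the (R)-epoxide gives the (R)-carbinol.

**Step 18**
Reactants: 25 A–B–C–D acid; 29 (2R)-1-[3,5-bis(benzyloxy)phenyl]propan-2-ol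
Product: 30 hexa-O-benzyl Hansforester A (the target with all six phenols as benzyl ethers)
Conditions: EDC·HCl, DMAP (cat.), CH2Cl2, 0 °C to rt
Reagents that add atoms: none
Why: Steglich esterification of an unhindered acid with an unhindered secondary alcohol; no bond to a stereocentre is broken.

**Step 19**
Reactants: 30 hexa-O-benzyl Hansforester A
Product: 31 Hansforester A
Conditions: H2 (1 atm), 10% Pd/C, EtOAc/EtOH, rt
Reagents that add atoms: none
Why: Hydrogenolysis of the six benzyl aryl ethers over palladium; the ester oxygens sit on homobenzylic carbons and are inert, and the neutral conditions spare the beta-acyloxy esters.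

## Compound list

1 | 3,5-bis(benzyloxy)phenol | Oc1cc(OCc2ccccc2)cc(OCc2ccccc2)c1 | starting material
2 | 3,5-bis(benzyloxy)phenyl N-isopropylcarbamate | CC(C)NC(=O)Oc1cc(OCc2ccccc2)cc(OCc2ccccc2)c1 | intermediate
3 | 3,5-bis(benzyloxy)phenyl N-(tert-butyldimethylsilyl)-N-isopropylcarbamate | CC(C)N(C(=O)Oc1cc(OCc2ccccc2)cc(OCc2ccccc2)c1)[Si](C)(C)C(C)(C)C | intermediate (not isolated)
4 | 2-lithio derivative of 3 (lithium at C2, between the carbamate oxygen and a benzyloxy group) | [Li]c1c(OC(=O)N(C(C)C)[Si](C)(C)C(C)(C)C)cc(OCc2ccccc2)cc1OCc1ccccc1 | intermediate (not isolated)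
5 | 3,5-bis(benzyloxy)-2-(trimethylsilyl)phenyl N-(tert-butyldimethylsilyl)-N-isopropylcarbamate | C[Si](C)(C)c1c(OC(=O)N(C(C)C)[Si](C)(C)C(C)(C)C)cc(OCc2ccccc2)cc1OCc1ccccc1 | intermediate (not isolated)
6 | 3,5-bis(benzyloxy)-2-(trimethylsilyl)phenyl N-isopropylcarbamate | C[Si](C)(C)c1c(OC(=O)NC(C)C)cc(OCc2ccccc2)cc1OCc1ccccc1 | intermediate
7 | 3,5-bis(benzyloxy)-2-(trimethylsilyl)phenol | C[Si](C)(C)c1c(O)cc(OCc2ccccc2)cc1OCc1ccccc1 | intermediate (not isolated)
8 | 3,5-bis(benzyloxy)-2-(trimethylsilyl)phenyl trifluoromethanesulfonate | C[Si](C)(C)c1c(OCc2ccccc2)cc(OCc2ccccc2)cc1OS(=O)(=O)C(F)(F)F | intermediate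
9 | diallyl malonate | C=CCOC(=O)CC(=O)OCC=C | starting material
10 | 3,5-bis(benzyloxy)benzyne | C1#CC(OCc2ccccc2)=CC(OCc2ccccc2)=C1 | intermediate (not isolated)
11 | allyl 2,4-bis(benzyloxy)-6-[2-(allyloxy)-2-oxoethyl]benzoate | C=CCOC(=O)Cc1cc(OCc2ccccc2)cc(OCc2ccccc2)c1C(=O)OCC=C | intermediate
12 | {2-[(allyloxy)carbonyl]-3,5-bis(benzyloxy)phenyl}acetic acid | OC(=O)Cc1cc(OCc2ccccc2)cc(OCc2ccccc2)c1C(=O)OCC=C | intermediate
13 | allyl 2,4-bis(benzyloxy)-6-{2-[methoxy(methyl)amino]-2-oxoethyl}benzoate | CON(C)C(=O)Cc1cc(OCc2ccccc2)cc(OCc2ccccc2)c1C(=O)OCC=C | intermediate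
14 | allyl 2,4-bis(benzyloxy)-6-(2-oxopropyl)benzoate | CC(=O)Cc1cc(OCc2ccccc2)cc(OCc2ccccc2)c1C(=O)OCC=C | intermediate
15 | allyl 2,4-bis(benzyloxy)-6-[(2R)-2-hydroxypropyl]benzoate | C[C@@H](O)Cc1cc(OCc2ccccc2)cc(OCc2ccccc2)c1C(=O)OCC=C | intermediate
16 | methyl 2,4-dihydroxy-6-methylbenzoate | COC(=O)c1c(C)cc(O)cc1O | starting material
17 | methyl 2,4-bis(benzyloxy)-6-methylbenzoate | COC(=O)c1c(C)cc(OCc2ccccc2)cc1OCc1ccccc1 | intermediate
18 | 2,4-bis(benzyloxy)-6-methylbenzoic acid | OC(=O)c1c(C)cc(OCc2ccccc2)cc1OCc1ccccc1 | intermediate
19 | tert-butyl (3S)-3-hydroxybutanoate | C[C@H](O)CC(=O)OC(C)(C)C | starting material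
20 | tert-butyl (3R)-3-{[2,4-bis(benzyloxy)-6-methylbenzoyl]oxy}butanoate | Cc1cc(OCc2ccccc2)cc(OCc2ccccc2)c1C(=O)O[C@H](C)CC(=O)OC(C)(C)C | intermediate
21 | (3R)-3-{[2,4-bis(benzyloxy)-6-methylbenzoyl]oxy}butanoic acid | Cc1cc(OCc2ccccc2)cc(OCc2ccccc2)c1C(=O)O[C@H](C)CC(=O)O | intermediate
22 | A–B–C allyl ester (all carbinol centres R) | Cc1cc(OCc2ccccc2)cc(OCc2ccccc2)c1C(=O)O[C@H](C)CC(=O)O[C@H](C)Cc1cc(OCc2ccccc2)cc(OCc2ccccc2)c1C(=O)OCC=C | intermediate
23 | A–B–C acid | Cc1cc(OCc2ccccc2)cc(OCc2ccccc2)c1C(=O)O[C@H](C)CC(=O)O[C@H](C)Cc1cc(OCc2ccccc2)cc(OCc2ccccc2)c1C(=O)O | intermediate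
24 | A–B–C–D tert-butyl ester | Cc1cc(OCc2ccccc2)cc(OCc2ccccc2)c1C(=O)O[C@H](C)CC(=O)O[C@H](C)Cc1cc(OCc2ccccc2)cc(OCc2ccccc2)c1C(=O)O[C@H](C)CC(=O)OC(C)(C)C | intermediate
25 | A–B–C–D acid | Cc1cc(OCc2ccccc2)cc(OCc2ccccc2)c1C(=O)O[C@H](C)CC(=O)O[C@H](C)Cc1cc(OCc2ccccc2)cc(OCc2ccccc2)c1C(=O)O[C@H](C)CC(=O)O | intermediate
26 | 1-bromo-3,5-bis(benzyloxy)benzene | Brc1cc(OCc2ccccc2)cc(OCc2ccccc2)c1 | starting material
27 | (R)-2-methyloxirane | C[C@@H]1CO1 | starting material
28 | [3,5-bis(benzyloxy)phenyl]magnesium bromide | Br[Mg]c1cc(OCc2ccccc2)cc(OCc2ccccc2)c1 | intermediate (not isolated)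
29 | (2R)-1-[3,5-bis(benzyloxy)phenyl]propan-2-ol | C[C@@H](O)Cc1cc(OCc2ccccc2)cc(OCc2ccccc2)c1 | intermediate
30 | hexa-O-benzyl Hansforester A | Cc1cc(OCc2ccccc2)cc(OCc2ccccc2)c1C(=O)O[C@H](C)CC(=O)O[C@H](C)Cc1cc(OCc2ccccc2)cc(OCc2ccccc2)c1C(=O)O[C@H](C)CC(=O)O[C@H](C)Cc1cc(OCc2ccccc2)cc(OCc2ccccc2)c1 | intermediate
31 | Hansforester A | Cc1cc(O)cc(O)c1C(=O)O[C@H](C)CC(=O)O[C@H](C)Cc1cc(O)cc(O)c1C(=O)O[C@H](C)CC(=O)O[C@H](C)Cc1cc(O)cc(O)c1 | target

## Step count and risk

Total: 19 steps. Longest linear sequence: 14 steps (steps 1–8, 13–16, 18, 19). Steps 9–12 (fragment A–B) and step 17 (ring E carbinol) are side branches.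

**Step 4 (key step).** The most likely failure is interruption of the insertion after the first C–C bond. If the aryl anion is protonated before it reaches the ester carbonyl, a simple alpha-aryl malonate results, and this acidic product can be arylated a second time. Ester carbonyls are weaker acceptors than the ketones usually used in acyl-alkylation, so this diversion is the main concern; partial erosion of regiochemistry by the C4 benzyloxy group is a lesser one.
Fallback, from acid 18 back to ketone 14: acid 18 would be alkylated with allyl bromide and K2CO3 in DMF to allyl 2,4-bis(benzyloxy)-6-methylbenzoate F1. Lateral lithiation of the C6 methyl group with LDA in THF at −78 °C and acylation of the benzylic anion with N-methoxy-N-methylacetamide would give ketone 14 directly, bypassing compounds 8 to 13.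

**Step 8.** The methyl and arylmethyl groups of 14 differ only moderately in size, so facial discrimination in the reduction may be incomplete. The product carbinol may also close onto the ortho ester during isolation on silica.
Fallback, from ketone 14 back to carbinol 15: reduction with NaBH4 and CeCl3·7H2O in MeOH at −40 °C with an acetic acid quench would give racemic allyl 2,4-bis(benzyloxy)-6-(2-hydroxypropyl)benzoate F2. Immobilised Candida antarctica lipase B with vinyl acetate in MTBE would acylate the R enantiomer selectively to allyl 6-[(2R)-2-acetoxypropyl]-2,4-bis(benzyloxy)benzoate F3, which is separated from the unreacted S enantiomer of F2 (recyclable by oxidation to 14). The same lipase with n-butanol would then remove the acetate under neutral conditions to give 15.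

**Step 15.** The activated beta-hydroxy ester may undergo elimination to the crotonate faster than the bulky, weakly nucleophilic ring C carboxylate can displace the oxyphosphonium group. Acyl transfer from the acid to the reduced azodicarboxylate is a second drain. Both consume late-stage acid 23.
Fallback, from acid 23 back to ester 24: acid 23 would be converted under neutral conditions with 1-chloro-N,N,2-trimethylprop-1-en-1-amine in CH2Cl2 into the A–B–C acid chloride F4. This would be treated with commercial tert-butyl (3R)-3-hydroxybutanoate, Et3N and DMAP, forming the ester by acyl substitution with retention and giving 24.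

**Step 13.** Activation of the beta-acyloxy acid 21 makes its alpha-hydrogens more acidic, so E1cB expulsion of the orsellinate carboxylate (crotonate formation) may compete with acyl transfer. Carbinol 15 may meanwhile lactonise.
Fallback, from ketone 14 back to ester 22: reduction of 14 with the (R)-Me-CBS oxazaborolidine and catecholborane would give allyl 2,4-bis(benzyloxy)-6-[(2S)-2-hydroxypropyl]benzoate F5. A Mitsunobu reaction of F5 with acid 21 (PPh3, DIAD, toluene) would then form the B-to-C ester with inversion to the R configuration, so that 21 acts only as a carboxylate nucleophile and is never activated.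

**Step 2.** Deprotonation may stray to a benzylic OCH2 position (followed by Wittig rearrangement) or to C4 between the two benzyloxy groups. The lithiated carbamate may also undergo anionic ortho-Fries migration if the temperature rises before the silyl chloride is added.
Fallback, from phenol 1 back to triflate 8: ortho-bromination of 1 with NBS in CH2Cl2 at −78 °C would give 2-bromo-3,5-bis(benzyloxy)phenol F6. Silylation with HMDS in THF at 65 °C would give [2-bromo-3,5-bis(benzyloxy)phenoxy]trimethylsilane F7. Bromine–lithium exchange with n-BuLi at −78 °C would trigger a 1,3-shift of silicon from oxygen to carbon, giving the lithium salt of 7, which is trapped with Tf2O to give 8.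

## Further compounds

F1 | step 4 | allyl 2,4-bis(benzyloxy)-6-methylbenzoate | C=CCOC(=O)c1c(C)cc(OCc2ccccc2)cc1OCc1ccccc1
F2 | step 8 | racemic allyl 2,4-bis(benzyloxy)-6-(2-hydroxypropyl)benzoate | CC(O)Cc1cc(OCc2ccccc2)cc(OCc2ccccc2)c1C(=O)OCC=C
F3 | step 8 | allyl 6-[(2R)-2-acetoxypropyl]-2,4-bis(benzyloxy)benzoate | CC(=O)O[C@H](C)Cc1cc(OCc2ccccc2)cc(OCc2ccccc2)c1C(=O)OCC=C
F4 | step 15 | A–B–C acid chloride (acid chloride of 23) | Cc1cc(OCc2ccccc2)cc(OCc2ccccc2)c1C(=O)O[C@H](C)CC(=O)O[C@H](C)Cc1cc(OCc2ccccc2)cc(OCc2ccccc2)c1C(=O)Cl
F5 | step 13 | allyl 2,4-bis(benzyloxy)-6-[(2S)-2-hydroxypropyl]benzoate | C[C@H](O)Cc1cc(OCc2ccccc2)cc(OCc2ccccc2)c1C(=O)OCC=C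
F6 | step 2 | 2-bromo-3,5-bis(benzyloxy)phenol | Oc1cc(OCc2ccccc2)cc(OCc2ccccc2)c1Br
F7 | step 2 | [2-bromo-3,5-bis(benzyloxy)phenoxy]trimethylsilane | C[Si](C)(C)Oc1cc(OCc2ccccc2)cc(OCc2ccccc2)c1Br
A1 | alternative 1 | methyl 2,4-dioxo-6-[(2R)-2-(tert-butyldimethylsilyloxy)propyl]cyclohexane-1-carboxylate | COC(=O)C1C(=O)CC(=O)CC1C[C@@H](C)O[Si](C)(C)C(C)(C)C
A2 | alternative 1 | (3E,6R)-6-(tert-butyldimethylsilyloxy)hept-3-en-2-one | CC(=O)/C=C/C[C@@H](C)O[Si](C)(C)C(C)(C)C
A3 | alternative 1 | dimethyl malonate | COC(=O)CC(=O)OC
A4 | alternative 2 | full chain with free ring C phenols and benzylated rings A and E | Cc1cc(OCc2ccccc2)cc(OCc2ccccc2)c1C(=O)O[C@H](C)CC(=O)O[C@H](C)Cc1cc(O)cc(O)c1C(=O)O[C@H](C)CC(=O)O[C@H](C)Cc1cc(OCc2ccccc2)cc(OCc2ccccc2)c1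
A5 | alternative 2 | diketo-dioxinone carrying units A and B: 2,2-dimethyl-1,3-dioxin-4-one with a 6-(2,4-dioxo-6-acyloxyheptyl) chain | CC1(C)OC(=O)C=C(CC(=O)CC(=O)C[C@@H](C)OC(=O)C[C@@H](C)OC(=O)c2c(C)cc(OCc3ccccc3)cc2OCc2ccccc2)O1
A6 | alternative 3 | (2R)-1-[3,5-bis(benzyloxy)phenyl]propan-2-yl (3R)-3-hydroxybutanoate (D–E alcohol; also the trapping alcohol of alternative 2) | O[C@H](C)CC(=O)O[C@H](C)Cc1cc(OCc2ccccc2)cc(OCc2ccccc2)c1
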